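**Plan**
- Retrosynthesis: cut the C8–O ferulate ester, then the two C11–CH3 bonds (back to a C7 methyl ester), then the C1–C5 bond of the cyclopentane while C5 is re-joined to C10. This gives a cis-fused 4,10-dimethyldecalin with an equatorial C1 mesylate, whose ring B leads back through a C7 ketone with a C8 silyl ether to the Wieland–Miescher ketone.
- Enabling feature: the tetrasubstituted C1=C10 alkene lies beside the C1–C5 fusion bond of a cyclopentane (C1–C5) fused to a cycloheptane (C1, C5–C10). This is what a C10 cation leaves behind once C5 of a 10-methyldecalin has moved from C10 to C1.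
- Forward order: ring B is annulated onto the cyclohexanedione (ring A); the C4 methyl, C8 oxygen and C7 carboxyl are added; step 13 then turns both six-membered rings into the five- and seven-membered rings at once; the C11 methyls and the ferulate come last.
- Stereochemistry: C10 from L-proline; C1 from hydride attack anti to the angular methyl; C4 and C8 by equilibration to equatorial positions; C5 and C7 by hydrogenation (cis fusion, then convex face). All four spectator centres pass through the shift unchanged, and the E-alkene arrives with ferulic acid.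

Key step: step 13

Remark: guaiane numbering is used for every bicyclic compound (decalins: ring A = C1–C5 and C10, ring B = C5–C10, C10 carries the angular methyl); α is the face of the C10 methyl in the decalins and of H5 in the hydroazulenes; the proline-derived (S)-Wieland–Miescher ketone is assumed to be brought to enantiopurity by crystallisation.

**Route**

Step 1
Reactants: 1 2-methylcyclohexane-1,3-dione; 2 methyl vinyl ketone
Product: 4 (S)-Wieland–Miescher ketone, via Michael triketone 3 (not isolated)
Conditions: AcOH (cat.), hydroquinone (cat.), H2O, 75 °C; then L-proline (5 mol%), DMSO, rt; recrystallisation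
Reagents that add atoms: none
Why: Michael addition followed by proline-mediated enamine aldol condensation (Hajos–Parrish–Eder–Sauer–Wiechert form of the Robinson annulation) should close ring B and set C10 as S, because the enamine attacks one of the two enantiotopic ring carbonyls under hydrogen-bond direction from the proline carboxylic acid.

Step 2
Reactants: 4 (S)-Wieland–Miescher ketone
Product: 5 1α-hydroxy enone
Conditions: NaBH4 (0.3 equiv), EtOH, −10 → 0 °C
Reagents that add atoms: none
Why: Chemoselective borohydride reduction of the saturated C1 ketone over the vinylogous enone carbonyl, with hydride arriving anti to the angular methyl so that the C1 hydroxyl ends up cis to it (α, S).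

Step 3
Reactants: 5 1α-hydroxy enone
Product: 6 1α-benzyloxy enone
Conditions: benzyl 2,2,2-trichloroacetimidate, TfOH (cat.), CH2Cl2–cyclohexane, 0 °C → rt
Reagents that add atoms: benzyl 2,2,2-trichloroacetimidate, N=C(OCc1ccccc1)C(Cl)(Cl)Cl
Why: Acid-catalysed imidate O-benzylation avoids base (which would enolise the enone) and gives an ether that survives the enolate, carbonylation and pyridine-moderated hydrogenation steps yet is removed in the hydrogenation of step 11.

Step 4
Reactants: 6 1α-benzyloxy enone
Product: 7 4-methylene dienone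
Conditions: CH2(OEt)2, POCl3, NaOAc, CHCl3, 65 °C
Reagents that add atoms: diethoxymethane, CCOCOCC
Why: γ-Methylenation as known for Δ4-3-keto steroids: the ethoxymethyl cation formed from the acetal attacks the γ-carbon (C4) of the dienol ether generated in situ, and loss of ethanol leaves the cross-conjugated 4-methylene enone.

Step 5
Reactants: 7 4-methylene dienone
Product: 9 4β-methyl enone, via 4α-methyl epimer 8 (not isolated)
Conditions: H2 (1 atm), RhCl(PPh3)3 (5 mol%), benzene, rt; then HCl (cat.), EtOH, rt
Reagents that add atoms: none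
Why: Homogeneous hydrogenation should reduce only the unhindered exocyclic alkene from the face away from the angular methyl (axial 4α-methyl), after which acid-mediated dienol equilibration moves the methyl to the equatorial 4β position, free of the 1,3-diaxial clash with the C10 methyl.

Step 6
Reactants: 9 4β-methyl enone
Product: 10 8β-hydroxy enone
Conditions: NaN(SiMe3)2, THF, −78 °C; then 3-phenyl-2-(phenylsulfonyl)oxaziridine, −78 °C; aqueous work-up
Reagents that add atoms: 3-phenyl-2-(phenylsulfonyl)oxaziridine, O=S(=O)(N1OC1c1ccccc1)c1ccccc1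
Why: Kinetic α′-deprotonation of the enone at C8 and oxaziridine oxygen transfer (enolate hydroxylation) place the oxygen regiospecifically at C8, anti to the angular methyl (β); this centre is corrected in step 8.

Step 7
Reactants: 10 8β-hydroxy enone
Product: 11 8β-silyloxy enone
Conditions: tert-butyldiphenylsilyl chloride, imidazole, DMF, rt
Reagents that add atoms: tert-butyldiphenylsilyl chloride, CC(C)(C)[Si](Cl)(c1ccccc1)c1ccccc1
Why: Standard silylation of the secondary ketol, with the diphenyl silyl ether chosen because it withstands the hot buffered acetic acid of step 13.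

Step 8
Reactants: 11 8β-silyloxy enone
Product: 13 cis-decalone with 8α-silyloxy group, via 8β-silyloxy cis-decalone 12 (not isolated)
Conditions: H2 (1 atm), Pd/C (10%), pyridine, rt; filter; then DBU (cat.), CH2Cl2, rt
Reagents that add atoms: none
Why: Hydrogenation of angularly methylated octalones over Pd/C in pyridine is known to add hydrogen to the fusion carbon on the face of the angular methyl (cis fusion, H5 α) while sparing benzyl ethers, and in the resulting chair the 8β-silyloxy group is axial and syn to C1, so enolisation with DBU should epimerise C8 to the equatorial α position.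

Step 9
Reactants: 13 cis-decalone with 8α-silyloxy group
Product: 14 C6=C7 enol triflate
Conditions: KN(SiMe3)2, THF, −78 °C; then PhNTf2, −78 → 0 °C
Reagents that add atoms: N-phenylbis(trifluoromethanesulfonimide), O=S(=O)(N(c1ccccc1)S(=O)(=O)C(F)(F)F)C(F)(F)F
Why: The hindered amide removes a proton from the C6 methylene and not from the silyloxy-bearing C8 methine (also the inherent enolisation direction of cis-fused decalones of this type), and O-triflation of the enolate fixes the C6=C7 regiochemistry.

Step 10
Reactants: 14 C6=C7 enol triflate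
Product: 15 unsaturated methyl ester
Conditions: Pd(OAc)2 (5 mol%), PPh3, CO (1 atm), MeOH, Et3N, DMF, 50 °C
Reagents that add atoms: carbon monoxide, [C-]#[O+]; methanol, CO
Why: Alkoxycarbonylation: oxidative addition of the enol triflate to zerovalent palladium formed in situ, CO insertion and methanolysis attach C11 to C7 as a methyl ester.

Step 11
Reactants: 15 unsaturated methyl ester
Product: 16 1α-hydroxy ester
Conditions: H2 (3 atm), Pd(OH)2/C, EtOAc, rt
Reagents that add atoms: none
Why: Heterogeneous hydrogenation should add to the convex α face (the β face of C6/C7 is screened by the axial C1 of ring A), setting H7 α and so the equatorial 7β ester trans to the 8α silyl ether, which is also the thermodynamically favoured arrangement, while the same catalyst hydrogenolyses the C1 benzyl ether.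

Step 12
Reactants: 16 1α-hydroxy ester
Product: 17 C1 mesylate
Conditions: MsCl, Et3N, CH2Cl2, 0 °C
Reagents that add atoms: methanesulfonyl chloride, CS(=O)(=O)Cl
Why: Sulfene-type mesylation is effective for hindered secondary alcohols, and the equatorial C1 hydroxyl is the only free hydroxyl in the molecule.

Step 13
Reactants: 17 C1 mesylate
Product: 18 hydroazulene ester
Conditions: KOAc, AcOH, 100 °C
Reagents that add atoms: none
Why: Ionisation of the equatorial C1 mesylate is assisted by the antiperiplanar C5–C10 σ bond, so C5 migrates from C10 to C1 (inversion at C1, retention at C5) and the tertiary C10 cation loses H1 to acetate to give the tetrasubstituted C1=C10 alkene. The closest known reaction type is the buffered acetolysis of cis-fused 1-decalyl sulfonates bearing an angular methyl group, a solvolytic Wagner–Meerwein rearrangement to hydroazulenes. The cyclopentane closes by this suprafacial 1,2-alkyl shift as the C1–C5 bond forms (ring A contracts), and the cycloheptane is ring B enlarged by insertion of C1 into the former C5–C10 bond. No stereocentre is created, and C4, C5, C7 and C8 are carried through unchanged. The step needs migration of C5 and not C9 or the methyl, which the locked chair–chair conformer secures (mesylate, 4-methyl, ester and silyl ether all equatorial, only C5–C10 anti to C1–O), and it needs proton loss from C1 and not from C9 or the methyl, which rests on the greater stability of the tetrasubstituted alkene aided by the inductive effect of the C8 oxygen on the C9 hydrogens. Keeping C11 at the ester oxidation level and C8 as an acid-stable silyl ether leaves no internal oxygen nucleophile that could trap the cation as a cyclic ether.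

Step 14
Reactants: 18 hydroazulene ester
Product: 19 C11 carbinol silyl ether
Conditions: MeMgBr (excess), THF, −20 °C → rt
Reagents that add atoms: methylmagnesium bromide, C[Mg]Br
Why: Double Grignard addition to the methyl ester gives the dimethyl carbinol, and the β-silyloxy group is too poor a leaving group for elimination to compete.

Step 15
Reactants: 19 C11 carbinol silyl ether
Product: 20 C8,C11 diol
Conditions: Bu4NF, THF, 45 °C
Reagents that add atoms: none
Why: Fluoride-mediated desilylation frees the secondary C8 hydroxyl without acid, which would endanger the tetrasubstituted alkene and the tertiary alcohol.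

Step 16
Reactants: 21 ferulic acid
Product: 23 4-O-silyl ferulic acid, via bis-silyl ferulate 22 (not isolated)
Conditions: tert-butyldimethylsilyl chloride (2.2 equiv), imidazole, DMF, rt; then K2CO3 (cat.), THF–MeOH–H2O, rt
Reagents that add atoms: tert-butyldimethylsilyl chloride, CC(C)(C)[Si](C)(C)Cl
Why: Exhaustive silylation followed by selective hydrolysis of the labile silyl ester leaves the phenol masked and the acid free, so the phenol cannot compete in the esterification.

Step 17
Reactants: 20 C8,C11 diol; 23 4-O-silyl ferulic acid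
Product: 24 O-silyl ferulate ester
Conditions: EDC·HCl, DMAP (cat.), CH2Cl2, rt
Reagents that add atoms: none
Why: Steglich esterification acylates the secondary C8 hydroxyl while the tertiary C11 hydroxyl is too hindered to react, and the E-alkene of the acid is untouched.

Step 18
Reactants: 24 O-silyl ferulate ester
Product: 25 CNP0241038.1
Conditions: Bu4NF, AcOH, THF, 0 °C
Reagents that add atoms: none
Why: The aryl silyl ether is far more labile to fluoride than the cinnamate ester, and acetic acid protonates the phenoxide so that ester cleavage or acyl transfer should not occur.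

**Compound list**

1 | 2-methylcyclohexane-1,3-dione | CC1C(=O)CCCC1=O | starting material
2 | methyl vinyl ketone (but-3-en-2-one) | CC(=O)C=C | starting material
3 | 2-methyl-2-(3-oxobutyl)cyclohexane-1,3-dione (Michael triketone, achiral) | CC(=O)CCC1(C)C(=O)CCCC1=O | intermediate (not isolated)
4 | (S)-Wieland–Miescher ketone, (8aS)-8a-methyl-3,4,8,8a-tetrahydronaphthalene-1,6(2H,7H)-dione; route numbering: C1 ketone, C5=C6–C7=O enone, 10α-methyl | O=C1CCCC2=CC(=O)CC[C@]12C | intermediate
5 | (4aS,5S)-5-hydroxy-4a-methyl-4,4a,5,6,7,8-hexahydronaphthalen-2(3H)-one; 1α-hydroxy enone, OH cis to the C10 methyl | O[C@H]1CCCC2=CC(=O)CC[C@]12C | intermediate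
6 | 1α-benzyloxy-10α-methyl enone (benzyl ether of 5, C5=C6–C7=O) | c1ccccc1CO[C@H]1CCCC2=CC(=O)CC[C@]12C | intermediate
7 | 1α-benzyloxy-10α-methyl-4-methylene dienone (C4=CH2, C5=C6–C7=O) | c1ccccc1CO[C@H]1CCC(=C)C2=CC(=O)CC[C@]12C | intermediate
8 | 1α-benzyloxy-4α,10α-dimethyl enone (axial 4-methyl, cis to the C10 methyl) | c1ccccc1CO[C@H]1CC[C@@H](C)C2=CC(=O)CC[C@]12C | intermediate (not isolated)
9 | 1α-benzyloxy-4β,10α-dimethyl enone (equatorial 4-methyl, trans to the C10 methyl) | c1ccccc1CO[C@H]1CC[C@H](C)C2=CC(=O)CC[C@]12C | intermediate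
10 | 1α-benzyloxy-8β-hydroxy-4β,10α-dimethyl enone (C8 OH trans to the C10 methyl) | c1ccccc1CO[C@H]1CC[C@H](C)C2=CC(=O)[C@H](O)C[C@]12C | intermediate
11 | 1α-benzyloxy-8β-(tert-butyldiphenylsilyloxy)-4β,10α-dimethyl enone | c1ccccc1CO[C@H]1CC[C@H](C)C2=CC(=O)[C@H](O[Si](c3ccccc3)(c3ccccc3)C(C)(C)C)C[C@]12C | intermediate
12 | cis-fused (5αH) 1α-benzyloxy-8β-(tert-butyldiphenylsilyloxy)-4β,10α-dimethyldecalin-7-one | c1ccccc1CO[C@H]1CC[C@H](C)[C@@H]2CC(=O)[C@H](O[Si](c3ccccc3)(c3ccccc3)C(C)(C)C)C[C@]12C | intermediate (not isolated)
13 | cis-fused (5αH) 1α-benzyloxy-8α-(tert-butyldiphenylsilyloxy)-4β,10α-dimethyldecalin-7-one | c1ccccc1CO[C@H]1CC[C@H](C)[C@@H]2CC(=O)[C@@H](O[Si](c3ccccc3)(c3ccccc3)C(C)(C)C)C[C@]12C | intermediate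
14 | C6=C7 enol triflate of 13 (7-trifluoromethanesulfonyloxy) | c1ccccc1CO[C@H]1CC[C@H](C)[C@@H]2C=C(OS(=O)(=O)C(F)(F)F)[C@@H](O[Si](c3ccccc3)(c3ccccc3)C(C)(C)C)C[C@]12C | intermediate
15 | methyl 1α-benzyloxy-8α-(tert-butyldiphenylsilyloxy)-4β,10α-dimethyl-5αH-octal-6-ene-7-carboxylate | c1ccccc1CO[C@H]1CC[C@H](C)[C@@H]2C=C(C(=O)OC)[C@@H](O[Si](c3ccccc3)(c3ccccc3)C(C)(C)C)C[C@]12C | intermediate
16 | methyl 1α-hydroxy-8α-(tert-butyldiphenylsilyloxy)-4β,10α-dimethyl-5αH-decalin-7β-carboxylate (cis-fused) | O[C@H]1CC[C@H](C)[C@@H]2C[C@H](C(=O)OC)[C@@H](O[Si](c3ccccc3)(c3ccccc3)C(C)(C)C)C[C@]12C | intermediate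
17 | methyl 1α-methanesulfonyloxy-8α-(tert-butyldiphenylsilyloxy)-4β,10α-dimethyl-5αH-decalin-7β-carboxylate (cis-fused; key-step precursor) | CS(=O)(=O)O[C@H]1CC[C@H](C)[C@@H]2C[C@H](C(=O)OC)[C@@H](O[Si](c3ccccc3)(c3ccccc3)C(C)(C)C)C[C@]12C | intermediate
18 | hydroazulene ester (key-step product): cyclopentane C1–C5 fused to cycloheptene C1,C5–C10, C1=C10, (4S,5S,7S,8S), 4β-methyl, 5αH, 7β-CO2Me, 8α-(tert-butyldiphenylsilyloxy), 10-methyl | CC(C)(C)[Si](c1ccccc1)(c1ccccc1)O[C@H]1CC(C)=C2CC[C@H](C)[C@@H]2C[C@@H]1C(=O)OC | intermediate
19 | (4S,5S,7S,8S)-8-(tert-butyldiphenylsilyloxy)guai-1(10)-en-11-ol | CC(C)(C)[Si](c1ccccc1)(c1ccccc1)O[C@H]1CC(C)=C2CC[C@H](C)[C@@H]2C[C@@H]1C(C)(C)O | intermediate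
20 | (4S,5S,7S,8S)-guai-1(10)-ene-8,11-diol (8α-OH, 7β-hydroxyisopropyl) | O[C@H]1CC(C)=C2CC[C@H](C)[C@@H]2C[C@@H]1C(C)(C)O | intermediate
21 | (E)-ferulic acid | COc1cc(/C=C/C(=O)O)ccc1O | starting material
22 | tert-butyldimethylsilyl (E)-4-O-(tert-butyldimethylsilyl)ferulate | COc1cc(/C=C/C(=O)O[Si](C)(C)C(C)(C)C)ccc1O[Si](C)(C)C(C)(C)C | intermediate (not isolated)
23 | (E)-4-O-(tert-butyldimethylsilyl)ferulic acid | COc1cc(/C=C/C(=O)O)ccc1O[Si](C)(C)C(C)(C)C | intermediate
24 | 8-O-[(E)-4-O-(tert-butyldimethylsilyl)feruloyl] ester of 20 | COc1cc(/C=C/C(=O)O[C@H]2CC(C)=C3CC[C@H](C)[C@@H]3C[C@@H]2C(C)(C)O)ccc1O[Si](C)(C)C(C)(C)C | intermediate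
25 | CNP0241038.1, (4S,5S,7S,8S)-8-O-(E)-feruloyl-guai-1(10)-ene-8,11-diol | COc1cc(/C=C/C(=O)O[C@H]2CC(C)=C3CC[C@H](C)[C@@H]3C[C@@H]2C(C)(C)O)ccc1O | target

**Step count and risks**

Total step count: 18. Longest linear sequence: 17 steps (steps 1–15, 17 and 18); step 16 is a one-step branch from ferulic acid.

Steps most likely to fail:

1. Step 13. After the shift, the C10 cation may lose a proton from C9 or from the methyl group instead of H1, giving alkene regioisomers. Fallback: the rearrangement and the placement of the alkene are separated. Setting out from 17, the acetolysis is run as before and the unseparated olefin mixture, containing the exocyclic 10(14)-alkene F1 and the 9-alkene F2, is heated with RhCl3·3H2O (cat.) in MeOH at 65 °C. Allylic hydrogen transfer through rhodium hydride intermediates should move both double bonds into the tetrasubstituted C1=C10 position, where the route is rejoined at 18.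

2. Step 8. Poor facial selectivity in the enone hydrogenation (trans fusion) or premature hydrogenolysis of the benzyl ether. Fallback: substrate-directed homogeneous hydrogenation through a temporary allylic alcohol. Setting out from 11, Luche reduction (NaBH4, CeCl3·7H2O, MeOH, −78 °C) should give the equatorial 7α allylic alcohol F3, hydride entering axially on the face away from the angular methyl. Its hydroxyl lies on the α face and should direct [Ir(cod)(PCy3)(py)]PF6/H2 (CH2Cl2, rt) to deliver H5 on that face, giving the cis-fused 7α-alcohol F4 without touching the benzyl ether. Dess–Martin oxidation returns to 12, which is equilibrated with DBU to 13 as in step 8.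

3. Step 4. The alkoxymethyl cation generated in situ may attack positions other than C4, or the cross-conjugated methylene dienone may oligomerise in the acidic medium. Fallback: the γ-carbon is functionalised stepwise through an isolated dienol ether. Setting out from 6, HC(OEt)3 with TsOH (cat.) gives the heteroannular dienol ethyl ether F5. Vilsmeier formylation (POCl3, DMF, then aqueous NaOAc) at C4 gives the 4-formyl dienol ether F6. NaBH4 reduction gives the 4-hydroxymethyl dienol ether F7. Dilute aqueous HCl in acetone hydrolyses the enol ether with loss of water, rejoining the route at 7.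

**Further compounds**

F1 | step 13 | methyl 8α-(tert-butyldiphenylsilyloxy)-4β-methyl-10-methylene-1βH,5αH-hydroazulene-7β-carboxylate (10(14)-alkene regioisomer of 18) | CC(C)(C)[Si](c1ccccc1)(c1ccccc1)O[C@H]1CC(=C)[C@H]2CC[C@H](C)[C@@H]2C[C@@H]1C(=O)OC
F2 | step 13 | methyl 8α-(tert-butyldiphenylsilyloxy)-4β,10-dimethyl-1βH,5αH-hydroazul-9-ene-7β-carboxylate (9-alkene regioisomer of 18) | CC(C)(C)[Si](c1ccccc1)(c1ccccc1)O[C@H]1C=C(C)[C@H]2CC[C@H](C)[C@@H]2C[C@@H]1C(=O)OC
F3 | step 8 | 1α-benzyloxy-8β-(tert-butyldiphenylsilyloxy)-4β,10α-dimethyl-octal-5-en-7α-ol (allylic alcohol) | c1ccccc1CO[C@H]1CC[C@H](C)C2=C[C@@H](O)[C@H](O[Si](c3ccccc3)(c3ccccc3)C(C)(C)C)C[C@]12C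
F4 | step 8 | cis-fused (5αH) 1α-benzyloxy-8β-(tert-butyldiphenylsilyloxy)-4β,10α-dimethyldecalin-7α-ol | c1ccccc1CO[C@H]1CC[C@H](C)[C@@H]2C[C@@H](O)[C@H](O[Si](c3ccccc3)(c3ccccc3)C(C)(C)C)C[C@]12C
F5 | step 4 | 1α-benzyloxy-7-ethoxy-10α-methyl-octa-4,6-diene (heteroannular dienol ethyl ether of 6) | c1ccccc1CO[C@H]1CCC=C2C=C(OCC)CC[C@]12C
F6 | step 4 | 1α-benzyloxy-7-ethoxy-10α-methyl-octa-4,6-diene-4-carbaldehyde | c1ccccc1CO[C@H]1CCC(C=O)=C2C=C(OCC)CC[C@]12C
F7 | step 4 | 1α-benzyloxy-7-ethoxy-4-hydroxymethyl-10α-methyl-octa-4,6-diene | c1ccccc1CO[C@H]1CCC(CO)=C2C=C(OCC)CC[C@]12C
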